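The route cuts the cross-conjugated dienone between its α-methylene carbon (the sp2 carbon on ring C5) and the side-chain carbonyl carbon. The key step exploits that both atoms are sp2 and lie outside the cyclohexanone ring. A neutral Pd/Cu thioester–vinylstannane coupling (Liebeskind–Srogl type) joins them. In one operation it delivers the complete dienone at its final oxidation level, next to the finished ring (four stereocentres, ketone, isovalerate) and a silyl-masked hydroperoxide. The precursor is a 1-substituted vinylstannane, made through the enol triflate of the methyl ketone left by ozonolysis of (R)-carvone. Carvone C5 relays C2, C3 and C6 by substrate control.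

Key step: step 16

Remark on numbering: ring atoms keep the carvone numbering throughout. C1 is the ring carbonyl carbon, C2 the methyl-bearing carbon, C3 the next carbon, C4 the CH2, C5 the carbon bearing the side chain, and C6 the remaining carbon. α is the ring face that carries the C5 side chain and β is the opposite face.
Assumption: compounds 1, 16, 17 and 19 and all reagents named under the conditions are taken as commercially available.

Step 1
Reactants: 1 (R)-(−)-carvone
Product: 2 (−)-cis-carveol [(1R,5R)-2-methyl-5-(prop-1-en-2-yl)cyclohex-2-en-1-ol; 1α-OH]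
Conditions: NaBH4, CeCl3·7H2O, MeOH, −20 °C → 0 °C
Reagents that add atoms: none
Why: Luche 1,2-reduction: hydride adds axially to the carbonyl of the half-chair that holds the isopropenyl group equatorial, so the new C1 carbinol is equatorial and cis (α) to the C5 substituent, and the enone C=C is not reduced.

Step 2
Reactants: 2 (−)-cis-carveol
Product: 3 2α,3α-epoxy-cis-carveol (1-OH, epoxide and isopropenyl all on the α face)
Conditions: VO(acac)2 (2 mol %), t-BuOOH (decane), toluene, 0 °C → rt
Reagents that add atoms: tert-butyl hydroperoxide CC(C)(C)OO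
Why: Hydroxyl-directed vanadium-catalysed epoxidation: the vanadate ester of the 1α-OH delivers oxygen to the α face of the allylic C2=C3 bond only, which sets C2 (final configuration) and C3 and leaves the isolated isopropenyl alkene untouched.

Step 3
Reactants: 3 2α,3α-epoxy-cis-carveol
Product: 4 1α-O-trimethylsilyl ether of 3
Conditions: TMSCl, imidazole, CH2Cl2, 0 °C
Reagents that add atoms: chlorotrimethylsilane C[Si](C)(C)Cl
Why: Silyl ether protection of the single hydroxyl group keeps C1 at the alcohol level, so that neither a second enolisable ketone nor an acidic O–H is present in step 5.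

Step 4
Reactants: 4 1α-O-trimethylsilyl ether
Product: 5 5α-acetyl compound (methyl ketone; 1α-OTMS, 2α,3α-epoxide)
Conditions: O3, CH2Cl2, −78 °C; then Me2S, −78 °C → rt
Reagents that add atoms: ozone [O-][O+]=O
Why: Ozonolysis with reductive work-up cleaves the only C=C bond to the methyl ketone and removes the one carbon that the coupling will replace, while C5 stays equatorial and unepimerised under neutral conditions.

Step 5
Reactants: 5 5α-acetyl compound
Product: 7 1α-hydroxy-2α,3α-epoxy enol triflate (ring C5 bears C(OTf)=CH2), via TMS-protected enol triflate 6 (not isolated)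
Conditions: KHMDS, THF, −78 °C; Comins' reagent, −78 °C; then citric acid, MeOH, rt
Reagents that add atoms: N-(5-chloropyridin-2-yl)bis(trifluoromethanesulfonimide) O=S(=O)(N(c1ccc(Cl)cn1)S(=O)(=O)C(F)(F)F)C(F)(F)F
Why: Kinetic deprotonation of the methyl ketone at its CH3 group and O-sulfonylation (enol triflate synthesis) give the 1,1-disubstituted enol triflate without touching a stereocentre, and the labile TMS ether is methanolysed in the acidic work-up.

Step 6
Reactants: 7 1α-hydroxy-2α,3α-epoxy enol triflate
Product: 8 2α,3α-epoxy ketone (C1 ketone, enol triflate at C5)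
Conditions: Dess–Martin periodinane, NaHCO3, CH2Cl2, 0 °C → rt
Reagents that add atoms: none
Why: Buffered Dess–Martin oxidation returns C1 to the ketone without opening the epoxide or touching the enol triflate.

Step 7
Reactants: 8 2α,3α-epoxy ketone
Product: 9 2α,3β-dihydroxy ketone (trans-diaxial diol, 2β-CH3)
Conditions: HClO4 (cat.), THF/H2O, rt → 40 °C
Reagents that add atoms: water O
Why: Acid-catalysed anti (SN2-type) hydrolysis of the α,β-epoxy ketone: water attacks C3, the carbon remote from the carbonyl, from the β face in the trans-diaxial mode (Fürst–Plattner rule), so C3 is inverted to 3β-OH while the 2α C–O bond is retained.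

Step 8
Reactants: 9 2α,3β-dihydroxy ketone
Product: 10 2α,3β-bis(triethylsilyloxy) ketone
Conditions: TESOTf, 2,6-lutidine, CH2Cl2, −78 °C → 0 °C
Reagents that add atoms: triethylsilyl trifluoromethanesulfonate CC[Si](CC)(CC)OS(=O)(=O)C(F)(F)F
Why: Silyl ether protection with a silyl triflate and a hindered pyridine base caps the secondary and the tertiary axial hydroxyl groups without enolising the ketone.

Step 9
Reactants: 10 2α,3β-bis(triethylsilyloxy) ketone
Product: 13 6β-hydroxy ketone (2α,3β-bis-OTES; enol triflate at C5), via TMS enol ether 11 (not isolated), via 6β-trimethylsilyloxy ketone 12 (not isolated)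
Conditions: TMSOTf, Et3N, CH2Cl2, 0 °C; crude enol ether, mCPBA, CH2Cl2, −20 °C; then citric acid (cat.), MeOH, 0 °C
Reagents that add atoms: 3-chloroperoxybenzoic acid O=C(OO)c1cccc(Cl)c1
Why: Rubottom oxidation: enolisation can only go towards C6 because C2 is quaternary, and the peracid attacks the enol ether from the β face, away from the C5 substituent and the axial 2α-OTES group, to give after silyl shift and mild methanolysis the equatorial 6β-alcohol, which is also the more stable epimer.

Step 10
Reactants: 13 6β-hydroxy ketone
Product: 14 6β-(3-methylbutanoyloxy) ketone (enol triflate at C5)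
Conditions: isovaleryl chloride, pyridine, DMAP (cat.), CH2Cl2, 0 °C → rt
Reagents that add atoms: 3-methylbutanoyl chloride CC(C)CC(=O)Cl
Why: DMAP-catalysed acylation of the only free hydroxyl group installs the isovalerate with retention at C6.

Step 11
Reactants: 14 6β-(3-methylbutanoyloxy) ketone
Product: 15 1-(ring-C5)-vinyl trimethylstannane (C5 bears C(SnMe3)=CH2)
Conditions: (Me3Sn)2, Pd(PPh3)4 (5 mol %), LiCl, THF, 60 °C
Reagents that add atoms: hexamethylditin C[Sn](C)(C)[Sn](C)(C)C
Why: Palladium-catalysed stannylation of an enol triflate with a distannane (Stille-type, chloride-assisted) exchanges C–OTf for C–SnMe3 at the same carbon under neutral conditions that spare the ester, ketone and silyl ethers.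

Step 12
Reactants: 16 diethylphosphonoacetic acid; 17 4-methylbenzenethiol
Product: 18 S-(4-methylphenyl) 2-(diethoxyphosphoryl)ethanethioate
Conditions: DCC, DMAP (cat.), CH2Cl2, 0 °C → rt
Reagents that add atoms: none
Why: Steglich-type carbodiimide coupling of the acid with the arenethiol gives the thioester-bearing phosphonate.

Step 13
Reactants: 19 2-methylprop-2-en-1-ol
Product: 20 2-methyl-2-(triethylsilylperoxy)propan-1-ol
Conditions: O2 (1 atm), Et3SiH, Co(thd)2 (5 mol %), ClCH2CH2Cl, rt
Reagents that add atoms: dioxygen O=O; triethylsilane CC[SiH](CC)CC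
Why: Mukaiyama–Isayama cobalt-catalysed hydroperoxysilylation: hydrogen-atom transfer to the CH2 terminus gives the tertiary radical (Markovnikov), which traps O2 and is capped by the silane, so the tertiary C–OO bond is formed regiospecifically and already protected.

Step 14
Reactants: 20 2-methyl-2-(triethylsilylperoxy)propan-1-ol
Product: 21 2-methyl-2-(triethylsilylperoxy)propanal
Conditions: Dess–Martin periodinane, NaHCO3, CH2Cl2, 0 °C
Reagents that add atoms: none
Why: Dess–Martin oxidation of the primary alcohol is safe here because the peroxide carbon bears no hydrogen, so a Kornblum–DeLaMare-type fragmentation is not possible.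

Step 15
Reactants: 21 2-methyl-2-(triethylsilylperoxy)propanal; 18 S-(4-methylphenyl) 2-(diethoxyphosphoryl)ethanethioate
Product: 22 S-(4-methylphenyl) (E)-4-methyl-4-(triethylsilylperoxy)pent-2-enethioate
Conditions: LiCl, i-Pr2NEt, MeCN, 0 °C → rt
Reagents that add atoms: none
Why: Horner–Wadsworth–Emmons olefination under Masamune–Roush conditions is mild enough for the silyl peroxide and, with the α-quaternary aldehyde, should give the (E)-enethioate.

Step 16
Reactants: 15 1-(ring-C5)-vinyl trimethylstannane; 22 S-(4-methylphenyl) (E)-4-methyl-4-(triethylsilylperoxy)pent-2-enethioate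
Product: 23 tris-TES-protected target (2α,3β-bis-OTES, side-chain OOTES)
Conditions: Pd2(dba)3 (5 mol %), P(2-furyl)3 (20 mol %), copper(I) diphenylphosphinate (1.5 equiv), THF, degassed, dark, rt → 45 °C
Reagents that add atoms: none
Why: Cu(I) binds the sulfur of 22 and Pd(0) inserts into the acyl C–S bond, the 1-substituted vinyl group of 15 passes from tin through copper (the phosphinate takes up Me3Sn) to the acyl-palladium, and reductive elimination joins the α-methylene carbon to the carbonyl carbon. The closest known reaction type is the Liebeskind–Srogl-type Pd-catalysed, Cu(I) diphenylphosphinate-mediated ketone synthesis from thiol esters and vinylstannanes under neutral conditions, supported by the known tolerance of O-protected peroxides to Pd(0) cross-coupling. No ring is closed and no stereocentre is created, and the (E)-alkene of 22 and the 1,1-disubstituted alkene of 15 are transferred unchanged. The step needs chemoselectivity for the thioester over the isovalerate, the hindered ring ketone and the O–O bond, which is secured because only the C–S bond is activated by the thiophilic copper, whose stoichiometric use also suppresses the cine substitution typical of 1-substituted vinylstannanes. The absence of base protects the epimerisable C6 (α-acyloxy ketone) and keeps the exocyclic alkene from shifting towards C5, and the thiolate is held as insoluble copper thiolate so that it should not add to the new enone.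

Step 17
Reactants: 23 tris-TES-protected target
Product: 24 CNP0239240.1 (target)
Conditions: HF·pyridine, pyridine, THF, 0 °C → rt (plastic vessel)
Reagents that add atoms: none
Why: Fluoride-mediated desilylation under buffered, weakly acidic conditions cleaves both Si–O(C) bonds and the Si–OO bond in one operation, without base that could epimerise C6, move the acyl group or trigger an α-ketol rearrangement.

Compound list
1 | (R)-(−)-carvone | C=C(C)[C@@H]1CC=C(C)C(=O)C1 | starting material
2 | (−)-cis-carveol, (1R,5R)-2-methyl-5-(prop-1-en-2-yl)cyclohex-2-en-1-ol | C=C(C)[C@@H]1CC=C(C)[C@H](O)C1 | intermediate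
3 | 2α,3α-epoxy-cis-carveol (1α-OH, 2β-CH3, 5α-isopropenyl) | C=C(C)[C@@H]1C[C@@H]2O[C@]2(C)[C@H](O)C1 | intermediate
4 | 1α-O-trimethylsilyl ether of 3 | C=C(C)[C@@H]1C[C@@H]2O[C@]2(C)[C@H](O[Si](C)(C)C)C1 | intermediate
5 | 5α-acetyl-2α,3α-epoxy-2β-methyl-1α-(trimethylsilyloxy)cyclohexane | CC(=O)[C@@H]1C[C@@H]2O[C@]2(C)[C@H](O[Si](C)(C)C)C1 | intermediate
6 | TMS-protected enol triflate (C5–C(OTf)=CH2, 1α-OTMS, 2α,3α-epoxide) | C=C(OS(=O)(=O)C(F)(F)F)[C@@H]1C[C@@H]2O[C@]2(C)[C@H](O[Si](C)(C)C)C1 | intermediate
7 | 1α-hydroxy-2α,3α-epoxy enol triflate | C=C(OS(=O)(=O)C(F)(F)F)[C@@H]1C[C@@H]2O[C@]2(C)[C@H](O)C1 | intermediate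
8 | 2α,3α-epoxy ketone bearing the enol triflate at C5 | C=C(OS(=O)(=O)C(F)(F)F)[C@@H]1C[C@@H]2O[C@]2(C)C(=O)C1 | intermediate
9 | 2α,3β-dihydroxy-2β-methyl ketone bearing the enol triflate at C5 | C=C(OS(=O)(=O)C(F)(F)F)[C@@H]1C[C@@H](O)[C@](C)(O)C(=O)C1 | intermediate
10 | 2α,3β-bis(triethylsilyloxy) ketone | C=C(OS(=O)(=O)C(F)(F)F)[C@@H]1C[C@@H](O[Si](CC)(CC)CC)[C@](C)(O[Si](CC)(CC)CC)C(=O)C1 | intermediate
11 | C1=C6 trimethylsilyl enol ether of 10 | C=C(OS(=O)(=O)C(F)(F)F)[C@@H]1C[C@@H](O[Si](CC)(CC)CC)[C@](C)(O[Si](CC)(CC)CC)C(O[Si](C)(C)C)=C1 | intermediate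
12 | 6β-trimethylsilyloxy ketone | C=C(OS(=O)(=O)C(F)(F)F)[C@@H]1C[C@@H](O[Si](CC)(CC)CC)[C@](C)(O[Si](CC)(CC)CC)C(=O)[C@H]1O[Si](C)(C)C | intermediate
13 | 6β-hydroxy ketone | C=C(OS(=O)(=O)C(F)(F)F)[C@@H]1C[C@@H](O[Si](CC)(CC)CC)[C@](C)(O[Si](CC)(CC)CC)C(=O)[C@H]1O | intermediate
14 | 6β-(3-methylbutanoyloxy) ketone, enol triflate | C=C(OS(=O)(=O)C(F)(F)F)[C@@H]1C[C@@H](O[Si](CC)(CC)CC)[C@](C)(O[Si](CC)(CC)CC)C(=O)[C@H]1OC(=O)CC(C)C | intermediate
15 | 6β-(3-methylbutanoyloxy) ketone, 1-substituted vinyl trimethylstannane | C=C([Sn](C)(C)C)[C@@H]1C[C@@H](O[Si](CC)(CC)CC)[C@](C)(O[Si](CC)(CC)CC)C(=O)[C@H]1OC(=O)CC(C)C | intermediate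
16 | diethylphosphonoacetic acid | CCOP(=O)(CC(=O)O)OCC | starting material
17 | 4-methylbenzenethiol | Cc1ccc(S)cc1 | starting material
18 | S-(4-methylphenyl) 2-(diethoxyphosphoryl)ethanethioate | CCOP(=O)(CC(=O)Sc1ccc(C)cc1)OCC | intermediate
19 | 2-methylprop-2-en-1-ol | C=C(C)CO | starting material
20 | 2-methyl-2-(triethylsilylperoxy)propan-1-ol | CC(C)(CO)OO[Si](CC)(CC)CC | intermediate
21 | 2-methyl-2-(triethylsilylperoxy)propanal | CC(C)(C=O)OO[Si](CC)(CC)CC | intermediate
22 | S-(4-methylphenyl) (E)-4-methyl-4-(triethylsilylperoxy)pent-2-enethioate | CC(C)(/C=C/C(=O)Sc1ccc(C)cc1)OO[Si](CC)(CC)CC | intermediate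
23 | tris-TES-protected target | C=C(C(=O)/C=C/C(C)(C)OO[Si](CC)(CC)CC)[C@@H]1C[C@@H](O[Si](CC)(CC)CC)[C@](C)(O[Si](CC)(CC)CC)C(=O)[C@H]1OC(=O)CC(C)C | intermediate
24 | CNP0239240.1, (1S,3S,4R,6S)-6-[(4E)-6-hydroperoxy-6-methyl-3-oxohepta-1,4-dien-2-yl]-3,4-dihydroxy-3-methyl-2-oxocyclohexyl 3-methylbutanoate | C=C(C(=O)/C=C/C(C)(C)OO)[C@@H]1C[C@@H](O)[C@](C)(O)C(=O)[C@H]1OC(=O)CC(C)C | target

Total step count: 17.
Longest linear sequence: 13 (steps 1–11, 16, 17).

Steps most likely to fail

Step 16 (key step). The O–O bond may be cleaved reductively by Cu(I) or Pd(0). Transfer of the hindered 1-substituted vinyl group may also be so slow that protodestannylation takes over. The fallback forms the same C–C bond by carbonyl addition and installs the peroxide afterwards. It sets out from enol triflate 14. Commercial 4-methylpent-3-en-1-ol is oxidised with Dess–Martin periodinane to 4-methylpent-3-enal F1. A Nozaki–Hiyama–Kishi reaction of 14 with F1 (CrCl2, cat. NiCl2, DMF) should give the allylic alcohol F2 as carbinol epimers, the hindered ring ketone and the ester being inert to the vinylchromium species. Buffered Dess–Martin oxidation gives the β,γ-unsaturated ketone F3. A Schenck ene reaction (O2, tetraphenylporphyrin, hν, CH2Cl2, low temperature) on the only electron-rich alkene places the tertiary hydroperoxide, with shift of the double bond into conjugation, to give the bis-TES hydroperoxide F4. F4 has to be separated from the regioisomeric ene product. HF·pyridine then brings the sequence back to the route at 24.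

Step 7. The deactivated α,β-epoxy ketone may open too slowly, and acid-induced acyl migration (ring contraction) or loss of regiocontrol may compete. The fallback opens the epoxide at the alcohol oxidation level under chelation control. It sets out from epoxy alcohol 7. Ti(Oi-Pr)4 binds the 1α-OH and the epoxide oxygen and directs benzoic acid to C3 from the β face (titanium-mediated opening of a 2,3-epoxy alcohol), giving the 3β-benzoate 1α,2α-diol F5. Dess–Martin oxidation can then only hit the free secondary 1α-OH and gives the keto benzoate F6. Brief methanolysis (K2CO3, MeOH, 0 °C) brings the sequence back to the route at 9.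

Step 9. Enolisation of the hindered ketone may be incomplete, the facial selectivity of the epoxidation of the enol ether may be poor, or TES groups may be lost in the methanolysis. The fallback replaces oxidation by substitution. It sets out from 10 through enol ether 11. N-Bromosuccinimide (THF, −78 °C) gives the 6-bromo ketone F7. Displacement with 3-methylbutanoic acid/Cs2CO3 in DMF, with equilibration of C6 through the enol to the equatorial β epimer, introduces the ester directly. The sequence comes back to the route at 14, bypassing 13.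

Further compounds
F1 | step 16 | 4-methylpent-3-enal | CC(C)=CCC=O
F2 | step 16 | allylic alcohol from the Nozaki–Hiyama–Kishi addition (carbinol epimers) | C=C(C(O)CC=C(C)C)[C@@H]1C[C@@H](O[Si](CC)(CC)CC)[C@](C)(O[Si](CC)(CC)CC)C(=O)[C@H]1OC(=O)CC(C)C
F3 | step 16 | β,γ-unsaturated α-methylene ketone | C=C(C(=O)CC=C(C)C)[C@@H]1C[C@@H](O[Si](CC)(CC)CC)[C@](C)(O[Si](CC)(CC)CC)C(=O)[C@H]1OC(=O)CC(C)C
F4 | step 16 | 2α,3β-bis-TES ether of the target (free hydroperoxide) | C=C(C(=O)/C=C/C(C)(C)OO)[C@@H]1C[C@@H](O[Si](CC)(CC)CC)[C@](C)(O[Si](CC)(CC)CC)C(=O)[C@H]1OC(=O)CC(C)C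
F5 | step 7 | 3β-benzoyloxy-1α,2α-diol enol triflate | C=C(OS(=O)(=O)C(F)(F)F)[C@@H]1C[C@@H](OC(=O)c2ccccc2)[C@](C)(O)[C@H](O)C1
F6 | step 7 | 3β-benzoyloxy-2α-hydroxy ketone enol triflate | C=C(OS(=O)(=O)C(F)(F)F)[C@@H]1C[C@@H](OC(=O)c2ccccc2)[C@](C)(O)C(=O)C1
F7 | step 9 | 6-bromo ketone (C6 epimers) | C=C(OS(=O)(=O)C(F)(F)F)[C@@H]1C[C@@H](O[Si](CC)(CC)CC)[C@](C)(O[Si](CC)(CC)CC)C(=O)C1Br
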